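The numbers in the tables come from a simulation with constants of no real substance; noise was put on by code.

If two mirror-image substrates compete for one single-handed catalyst, I count what is left of each, not what was made.

in all of them: free catalyst 8 mol%

|  | left-handed substrate | right-handed substrate | coupling partner | impurity | remark | time |
|---|---|---|---|---|---|---|
| cedar | 0.075 M | 0.075 M | 3 equiv | 1.7 mM | run made earlier |  |
| ochre | 0.050 M | 0.050 M | 3.00 equiv | 1.7 mM |  | 10 min |
| red | 0.050 M | 0.050 M | 3.00 equiv | 5.0 mM |  | 10 min |

cedar run (percent of the left-handed substrate and right-handed substrate together charged)

| time / min | left-handed product / % | right-handed product / % |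
|---|---|---|
| 0.333 | 10.6 | 3.5 |
| 0.833 | 18.1 | 6.9 |
| 1.50 | 24.4 | 10.1 |
| 2.50 | 30.5 | 10.7 |
| 4.00 | 31.6 | 15.0 |

(scatter of a reading: 1 percentage point)

- free catalyst is single-handed; left-handed substrate and right-handed substrate are mirror images of each other, charged as a racemate, each of them at the stated concentration
- steps that have been proposed: coupling partner + free catalyst + left-handed substrate -> free catalyst + left-handed product; coupling partner + free catalyst + right-handed substrate -> free catalyst + right-handed product; 2 free catalyst -> spent catalyst A; coupling partner -> decomposition product; free catalyst + impurity -> spent catalyst B
- an excess is the difference of the two amounts in percent of their sum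
- an excess is below zero if the other one leads
- no earlier run changes the charge of impurity; that part of a forecast is a guess
- no earlier run changes the charge of free catalyst; that part of a forecast is a guess

1. which of the two ends with the higher excess of left-handed product over right-handed product in the product ("neither" if they lie within 2 percentage points) (ochre / red / neither)
2. excess of left-handed product over right-handed product in the product at the end, ochre
3. excess of left-handed product over right-handed product in the product at the end, red

Each substrate is half of the charge, so its fraction left is one minus twice its product share. Summed over the cedar readings, the logarithm of the left-handed fraction over that of the right-handed fraction reads 3.16. This selectivity factor s turns one fraction left into the other, since free catalyst and coupling partner cancel in the ratio.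

How far the left-handed substrate gets depends on how much catalyst works, so I keep its ledger. I book the impurity first, mole for mole, which is a guess because no earlier run varies it.

| Flask | Free catalyst charged | Taken by impurity | Left to work | Coupling partner |
|---|---|---|---|---|
| cedar | 6.00 mM | 1.7 mM | 4.30 mM | 0.225 M |
| ochre | 4.00 mM | 1.7 mM | 2.30 mM | 0.150 M |
| red | 4.00 mM | 4.00 mM | none booked | 0.150 M |

With catalyst dying in pairs, its summed working time grows slowly, with the logarithm of working catalyst times time. Working catalyst times time for ochre at 10 min is 1.34 times that for cedar at 4.00 min; as a rough step I take the two summed working times as equal and scale by coupling partner alone. The negative logarithm of ochre's left-handed fraction left is then 0.666. I reckon that this leaves 51.4% of the left-handed substrate and, through s, 81.0% of the right-handed, for an excess of 43.8%. By this booking I expect little conversion in red, so I put its excess near (s−1)/(s+1), 51.9%, which is higher than my figure for ochre.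

The forecast gives 43% for ochre and 49% for red, against my 43.8% and 51.9%, and names red as the higher, noting that “The impurity rate is a guess”.

The flask gives 40.5% for ochre and 49.7% for red, so red ends higher.

    coupling partner + free catalyst + left-handed substrate → free catalyst + left-handed product (k = 1000 L² mol⁻² min⁻¹)
    coupling partner + free catalyst + right-handed substrate → free catalyst + right-handed product (k = 330 L² mol⁻² min⁻¹)
    2 free catalyst → spent catalyst A (k = 160 L mol⁻¹ min⁻¹)
    coupling partner → decomposition product (k = 4.40 × 10⁻⁴ min⁻¹)
    free catalyst + impurity → spent catalyst B (k = 4300 L mol⁻¹ min⁻¹)

At 10.0 min, red holds 23.3% of its impurity beside 0% free catalyst, with 95.9% of the catalyst as spent catalyst B. Ochre keeps 44% of its left-handed substrate, which s turns into 77.1% of the right-handed, and the flask holds 76%. A neighbouring flask, set up as red but charged with 20 mol% free catalyst, keeps 35% of its left-handed substrate. From that, s gives 71.8% of the right-handed and an excess of 39.5%, and that flask stands at 71% and 37.9%.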